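Ring B (C4a, C5, C6, C7, C8, C8a) is opened at C5–C6. A ligand-controlled copper hydride hydroalkylation closes it and sets the C5 stereocentre in one operation, adding only hydrogen: Cu–H adds across an (E)-non-1-enyl group on C4a and the resulting C5–Cu bond displaces a bromide on C6. The step exploits C5 as the benzylic-type carbon on C4a of the aromatic N-methoxy-4-pyridone ring A, which directs copper to C5, while the C8a side chain delivers C6 for a six-membered closure. The precursor, a monocyclic pyridone carrying the alkenyl group and a 3-bromopropyl chain, is built from allomaltol by hydroxymethylation, lateral hydroxyethylation, methoxyamine exchange, iodination and Suzuki coupling.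

Key step: step 9

Numbering: the bicyclic compounds use quinolinone numbering (N1, C2, C3, C4, C4a, C5 to C8, C8a; C1' is the first carbon of the octyl chain); monocyclic intermediates are named by their own ring numbering. The target stereocentre C5 is (R).

Whichever antipode of DTBM-SEGPHOS gives (5R)-12 from alkenylpyridone 11 is used in step 9.

Step 1
Reactants: 1 allomaltol (5-hydroxy-2-methyl-4H-pyran-4-one)
Product: 2 3-hydroxy-2-(hydroxymethyl)-6-methyl-4H-pyran-4-one
Conditions: 37% aq. HCHO (1.1 equiv), NaOH (1.1 equiv), H2O, rt; then HCl to pH 1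
Reagents that add atoms: formaldehyde, C=O
Why: The enolate of the 5-hydroxy group attacks formaldehyde through the only free ortho ring carbon in an aldol-type (Lederer–Manasse) hydroxymethylation that is routine for allomaltol and kojic acid.

Step 2
Reactants: 2 3-hydroxy-2-(hydroxymethyl)-6-methyl-4H-pyran-4-one
Product: 3 2-(hydroxymethyl)-3-methoxy-6-methyl-4H-pyran-4-one
Conditions: MeI (1.2 equiv), K2CO3 (1.5 equiv), DMF, rt
Reagents that add atoms: iodomethane, CI
Why: Williamson O-methylation in which carbonate deprotonates only the acidic enolic 3-OH, so the primary alcohol should stay free.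

Step 3
Reactants: 3 2-(hydroxymethyl)-3-methoxy-6-methyl-4H-pyran-4-one
Product: 4 2-{[tert-butyl(diphenyl)silyl]oxymethyl}-3-methoxy-6-methyl-4H-pyran-4-one
Conditions: TBDPSCl (1.1 equiv), imidazole (2 equiv), DMF, rt
Reagents that add atoms: tert-butyl(chloro)diphenylsilane, CC(C)(C)[Si](Cl)(c1ccccc1)c1ccccc1
Why: Imidazole-promoted silylation of the primary alcohol; the TBDPS ether is chosen because it should survive the amide base, hot pyridinium chloride, aqueous carbonate and the alkoxide/silane medium of later steps.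

Step 4
Reactants: 4 2-{[tert-butyl(diphenyl)silyl]oxymethyl}-3-methoxy-6-methyl-4H-pyran-4-one
Product: 6 2-{[tert-butyl(diphenyl)silyl]oxymethyl}-6-(3-hydroxypropyl)-3-methoxy-4H-pyran-4-one, via lithium dienolate 5 (not isolated)
Conditions: LiN(SiMe3)2 (1.15 equiv), THF, −78 °C; ethylene oxide (4 equiv), BF3·OEt2 (1.2 equiv, promoter), −78 to −40 °C; aq. NH4Cl
Reagents that add atoms: ethylene oxide, C1CO1
Why: Lateral (vinylogous) deprotonation of the 6-methyl group of a 2-methyl-4-pyranone gives a dienolate that opens the epoxide at carbon (C8 then carries C7 and C6), the silyloxymethyl protons being shielded and kinetically less acidic.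

Step 5
Reactants: 6 2-{[tert-butyl(diphenyl)silyl]oxymethyl}-6-(3-hydroxypropyl)-3-methoxy-4H-pyran-4-one
Product: 7 2-{[tert-butyl(diphenyl)silyl]oxymethyl}-6-(3-hydroxypropyl)-1,3-dimethoxypyridin-4(1H)-one
Conditions: MeONH2·HCl (5 equiv), pyridine, EtOH, 90 °C, sealed tube
Reagents that add atoms: O-methylhydroxylamine hydrochloride, CON.Cl
Why: 4-Pyranone to 4-pyridone exchange (conjugate addition of the amine, ring opening, ring closure through nitrogen, loss of water), the course followed by alkylamines and hydroxylamine with 3-alkoxy-4-pyranones.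

Step 6
Reactants: 7 2-{[tert-butyl(diphenyl)silyl]oxymethyl}-6-(3-hydroxypropyl)-1,3-dimethoxypyridin-4(1H)-one
Product: 8 2-{[tert-butyl(diphenyl)silyl]oxymethyl}-6-(3-hydroxypropyl)-5-iodo-1,3-dimethoxypyridin-4(1H)-one
Conditions: NIS (1.1 equiv), MeCN, rt, dark
Reagents that add atoms: N-iodosuccinimide, O=C1CCC(=O)N1I
Why: Electrophilic iodination at C5, the only free ring carbon and the nucleophilic α-carbon of the vinylogous amide.

Step 7
Reactants: 8 2-{[tert-butyl(diphenyl)silyl]oxymethyl}-6-(3-hydroxypropyl)-5-iodo-1,3-dimethoxypyridin-4(1H)-one; 9 (E)-non-1-en-1-ylboronic acid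
Product: 10 2-{[tert-butyl(diphenyl)silyl]oxymethyl}-6-(3-hydroxypropyl)-1,3-dimethoxy-5-[(E)-non-1-en-1-yl]pyridin-4(1H)-one
Conditions: Pd(dppf)Cl2 (5 mol%), K2CO3 (3 equiv), 1,4-dioxane/H2O 4:1, 80 °C
Reagents that add atoms: none
Why: Suzuki–Miyaura coupling of the iodopyridone with an alkenylboronic acid, which should proceed with retention of the E geometry and tolerate the free alcohol.

Step 8
Reactants: 10 2-{[tert-butyl(diphenyl)silyl]oxymethyl}-6-(3-hydroxypropyl)-1,3-dimethoxy-5-[(E)-non-1-en-1-yl]pyridin-4(1H)-one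
Product: 11 6-(3-bromopropyl)-2-{[tert-butyl(diphenyl)silyl]oxymethyl}-1,3-dimethoxy-5-[(E)-non-1-en-1-yl]pyridin-4(1H)-one
Conditions: CBr4 (1.3 equiv), PPh3 (1.4 equiv), CH2Cl2, 0 °C
Reagents that add atoms: carbon tetrabromide, BrC(Br)(Br)Br
Why: Appel bromination of the only free primary alcohol under neutral conditions that should leave the alkene, the silyl ether and the N–OMe group untouched.

Step 9
Reactants: 11 6-(3-bromopropyl)-2-{[tert-butyl(diphenyl)silyl]oxymethyl}-1,3-dimethoxy-5-[(E)-non-1-en-1-yl]pyridin-4(1H)-one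
Product: 12 (5R)-2-{[tert-butyl(diphenyl)silyl]oxymethyl}-1,3-dimethoxy-5-octyl-5,6,7,8-tetrahydroquinolin-4(1H)-one
Conditions: Cu(OAc)2 (6 mol%), DTBM-SEGPHOS (6.6 mol%, the enantiomer that gives 5R), (MeO)2MeSiH (3 equiv), LiOMe (3 equiv), THF, 40 °C
Reagents that add atoms: none
Why: The bisphosphine-ligated copper hydride formed from Cu(OAc)2, the ligand and the silane adds syn across the C5=C1' bond of 11 with hydride to C1' and copper to C5, because only there is the carbon–copper bond benzylic/allylic to the C4a=C8a π-system of pyridone ring A and within reach of the C4 carbonyl oxygen; the secondary alkylcopper then displaces the primary bromide at C6 with retention at C5, and LiOMe with the silane returns the CuBr complex to CuH. The closest known reaction type is the CuH-catalysed enantioselective intramolecular hydroalkylation of halide-tethered vinyl arenes. Ring B (C5, C4a, C8a, C8, C7, C6) closes in the 6-exo-tet mode at the C5–C6 bond. The C5 stereocentre is set by the chiral bisphosphine, which selects the face of the (E)-alkene in the hydrocupration, and it is carried unchanged through the stereoretentive alkylation to give (5R). The step needs copper delivery to C5 rather than C1' and preference for the alkene over the C–Br bond and over ring A: the first follows from conjugation with ring A, the second from the fast hydrocupration of aryl-type alkenes and from the fully substituted, vinylogous-amide character of the N-methoxypyridone, a poor hydride acceptor. The silyl ether keeps the hydroxymethyl group from quenching the alkylcopper.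

Step 10
Reactants: 12 (5R)-2-{[tert-butyl(diphenyl)silyl]oxymethyl}-1,3-dimethoxy-5-octyl-5,6,7,8-tetrahydroquinolin-4(1H)-one
Product: 13 (5R)-2-(hydroxymethyl)-1,3-dimethoxy-5-octyl-5,6,7,8-tetrahydroquinolin-4(1H)-one
Conditions: Bu4NF (1.2 equiv), THF, 0 °C to rt
Reagents that add atoms: none
Why: Fluoride cleavage of the silyl ether; C5–H is not acidic (cross-conjugated position), so the stereocentre should not be touched.

Compound list
1 | allomaltol, 5-hydroxy-2-methyl-4H-pyran-4-one | Cc1cc(=O)c(O)co1 | starting material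
2 | 3-hydroxy-2-(hydroxymethyl)-6-methyl-4H-pyran-4-one | Cc1cc(=O)c(O)c(CO)o1 | intermediate
3 | 2-(hydroxymethyl)-3-methoxy-6-methyl-4H-pyran-4-one | Cc1cc(=O)c(OC)c(CO)o1 | intermediate
4 | 2-{[tert-butyl(diphenyl)silyl]oxymethyl}-3-methoxy-6-methyl-4H-pyran-4-one | Cc1cc(=O)c(OC)c(CO[Si](c2ccccc2)(c2ccccc2)C(C)(C)C)o1 | intermediate
5 | lithium dienolate of 4, lithium 6-{[tert-butyl(diphenyl)silyl]oxymethyl}-5-methoxy-2-methylidene-2H-pyran-4-olate | [Li]OC1=CC(=C)OC(CO[Si](c2ccccc2)(c2ccccc2)C(C)(C)C)=C1OC | intermediate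
6 | 2-{[tert-butyl(diphenyl)silyl]oxymethyl}-6-(3-hydroxypropyl)-3-methoxy-4H-pyran-4-one | OCCCc1cc(=O)c(OC)c(CO[Si](c2ccccc2)(c2ccccc2)C(C)(C)C)o1 | intermediate
7 | 2-{[tert-butyl(diphenyl)silyl]oxymethyl}-6-(3-hydroxypropyl)-1,3-dimethoxypyridin-4(1H)-one | OCCCc1cc(=O)c(OC)c(CO[Si](c2ccccc2)(c2ccccc2)C(C)(C)C)n1OC | intermediate
8 | 2-{[tert-butyl(diphenyl)silyl]oxymethyl}-6-(3-hydroxypropyl)-5-iodo-1,3-dimethoxypyridin-4(1H)-one | OCCCc1c(I)c(=O)c(OC)c(CO[Si](c2ccccc2)(c2ccccc2)C(C)(C)C)n1OC | intermediate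
9 | (E)-non-1-en-1-ylboronic acid | CCCCCCC/C=C/B(O)O | starting material
10 | 2-{[tert-butyl(diphenyl)silyl]oxymethyl}-6-(3-hydroxypropyl)-1,3-dimethoxy-5-[(E)-non-1-en-1-yl]pyridin-4(1H)-one | OCCCc1c(/C=C/CCCCCCC)c(=O)c(OC)c(CO[Si](c2ccccc2)(c2ccccc2)C(C)(C)C)n1OC | intermediate
11 | 6-(3-bromopropyl)-2-{[tert-butyl(diphenyl)silyl]oxymethyl}-1,3-dimethoxy-5-[(E)-non-1-en-1-yl]pyridin-4(1H)-one | BrCCCc1c(/C=C/CCCCCCC)c(=O)c(OC)c(CO[Si](c2ccccc2)(c2ccccc2)C(C)(C)C)n1OC | intermediate
12 | (5R)-2-{[tert-butyl(diphenyl)silyl]oxymethyl}-1,3-dimethoxy-5-octyl-5,6,7,8-tetrahydroquinolin-4(1H)-one | CCCCCCCC[C@@H]1CCCc2c1c(=O)c(OC)c(CO[Si](c3ccccc3)(c3ccccc3)C(C)(C)C)n2OC | intermediate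
13 | (5R)-2-(hydroxymethyl)-1,3-dimethoxy-5-octyl-5,6,7,8-tetrahydroquinolin-4(1H)-one | CCCCCCCC[C@@H]1CCCc2c1c(=O)c(OC)c(CO)n2OC | target

Total step count: 10.
Longest linear sequence: 10 steps (1 to 13); boronic acid 9 is used as purchased.

Steps most likely to fail

Step 9. Hydrocupration of the hindered, twisted and electron-rich alkenyl group may be slow, so that reduction of the carbon–bromine bond, attack of methoxide on the bromide or plain saturation of the alkene overtakes ring closure. Face selection may also be poor because the alkene is flanked on both sides. Fallback: the same C5–C6 bond is closed by ring-closing metathesis and the stereocentre is set afterwards by asymmetric hydrogenation. It sets out from iodide 8. Suzuki coupling (Pd(dppf)Cl2, K2CO3) with 2-(dec-1-en-2-yl)-4,4,5,5-tetramethyl-1,3,2-dioxaborolane F1, made from dec-1-yne by NHC–CuCl-catalysed Markovnikov protoboration with bis(pinacolato)diboron and MeOH, should give the 5-(dec-1-en-2-yl)pyridone alcohol F2. Dess–Martin oxidation then gives aldehyde F3, and Wittig methylenation with Ph3P=CH2 gives diene F4. The second-generation Hoveyda–Grubbs catalyst should close ring B with loss of ethylene to the C5=C6 alkene, 5-octyl-7,8-dihydroquinolinone F5. Hydrogenation of this cyclic trisubstituted aryl-type alkene with a cationic iridium phosphine–oxazoline catalyst, [Ir(cod)(tBu-PHOX)]BArF, under H2 (ligand enantiomer chosen for the (5R) product) comes back to the route at 12.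

Step 5. The weakly nucleophilic alkoxyamine may fail to open the 2,6-dialkylated pyranone or stall at an open-chain oxime ether, and long heating may loosen the silyl ether. Fallback: nitrogen is brought in with the more nucleophilic hydroxylamine and the methyl group is put on oxygen afterwards. From 6, NH2OH·HCl and NaOAc in EtOH/H2O at reflux should give the 1-hydroxypyridin-4-one F6. MeI with K2CO3 in DMF then methylates the acidic N–OH selectively and comes back to the route at 7.

Step 4. The delocalised dienolate may open the epoxide sluggishly, BF3 may tie up the dienolate oxygen, and ethylene oxide may oligomerise, so that 4 is returned. Fallback: the three-carbon arm is built with a soft alkylating agent and trimmed oxidatively. From 4, the same dienolate (LiN(SiMe3)2, THF, −78 °C) is alkylated with allyl bromide to the but-3-enyl pyranone F7. Lemieux–Johnson cleavage (OsO4 cat., NaIO4, 2,6-lutidine, dioxane/H2O) gives aldehyde F8, and NaBH4 in MeOH at −40 °C reduces the aldehyde selectively, coming back to the route at 6.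

Further compounds
F1 | step 9 | 2-(dec-1-en-2-yl)-4,4,5,5-tetramethyl-1,3,2-dioxaborolane | C=C(CCCCCCCC)B1OC(C)(C)C(C)(C)O1
F2 | step 9 | 2-{[tert-butyl(diphenyl)silyl]oxymethyl}-5-(dec-1-en-2-yl)-6-(3-hydroxypropyl)-1,3-dimethoxypyridin-4(1H)-one | OCCCc1c(C(=C)CCCCCCCC)c(=O)c(OC)c(CO[Si](c2ccccc2)(c2ccccc2)C(C)(C)C)n1OC
F3 | step 9 | 3-[6-{[tert-butyl(diphenyl)silyl]oxymethyl}-3-(dec-1-en-2-yl)-1,5-dimethoxy-4-oxo-1,4-dihydropyridin-2-yl]propanal | O=CCCc1c(C(=C)CCCCCCCC)c(=O)c(OC)c(CO[Si](c2ccccc2)(c2ccccc2)C(C)(C)C)n1OC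
F4 | step 9 | 6-(but-3-en-1-yl)-2-{[tert-butyl(diphenyl)silyl]oxymethyl}-5-(dec-1-en-2-yl)-1,3-dimethoxypyridin-4(1H)-one | C=CCCc1c(C(=C)CCCCCCCC)c(=O)c(OC)c(CO[Si](c2ccccc2)(c2ccccc2)C(C)(C)C)n1OC
F5 | step 9 | 2-{[tert-butyl(diphenyl)silyl]oxymethyl}-1,3-dimethoxy-5-octyl-7,8-dihydroquinolin-4(1H)-one | CCCCCCCCC1=CCCc2c1c(=O)c(OC)c(CO[Si](c3ccccc3)(c3ccccc3)C(C)(C)C)n2OC
F6 | step 5 | 2-{[tert-butyl(diphenyl)silyl]oxymethyl}-1-hydroxy-6-(3-hydroxypropyl)-3-methoxypyridin-4(1H)-one | OCCCc1cc(=O)c(OC)c(CO[Si](c2ccccc2)(c2ccccc2)C(C)(C)C)n1O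
F7 | step 4 | 6-(but-3-en-1-yl)-2-{[tert-butyl(diphenyl)silyl]oxymethyl}-3-methoxy-4H-pyran-4-one | C=CCCc1cc(=O)c(OC)c(CO[Si](c2ccccc2)(c2ccccc2)C(C)(C)C)o1
F8 | step 4 | 3-[6-{[tert-butyl(diphenyl)silyl]oxymethyl}-5-methoxy-4-oxo-4H-pyran-2-yl]propanal | O=CCCc1cc(=O)c(OC)c(CO[Si](c2ccccc2)(c2ccccc2)C(C)(C)C)o1
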